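The 14-membered carbocycle (C1–C14; δ-lactone O–C3–C2–C1–C15–C16) is cut at C5–C6. C4, a methyl carbinol flanked by the CH2 group C5, is read as an opened 2,2-disubstituted oxirane, and C6 becomes an allylic carbon once the C7–OOH/C8=CH2 unit is traced back to a C7=C8 alkene. In one operation a sulfonyl-stabilised allyl anion at C6 opens the C4–C5 epoxide at C5: the carbocycle closes and the C4 alcohol appears with its configuration untouched. The precursor is an open chain carrying an (E)-allylic phenyl sulfone at C6, the (11S,12S)-epoxide, TBS ethers on O3 and O16, and the terminal (4S)-epoxide.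

Key step: step 18

Remark: C17–C20 denote the methyl groups on C15, C4, C8 and C12; the target is taken as (1R,3R,4S,7S,11S,12S,15S); the ring closure creates C6 as an additional, uncontrolled stereocentre (both epimers are carried) that is erased in step 19, and a possible silyl shift from O3 to the new O4 alkoxide is harmless because both silyl groups are removed together in step 20.

Step 1
Reactants: 1 geranyl acetate
Product: 2 (2E,6E)-8-hydroxy-3,7-dimethylocta-2,6-dien-1-yl acetate
Conditions: SeO2 (cat.), t-BuOOH, salicylic acid (cat.), CH2Cl2, 23 °C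
Reagents that add atoms: SeO2, O=[Se]=O (transfers the oxygen); tert-butyl hydroperoxide, CC(C)(C)OO (reoxidises selenium)
Why: Riley allylic oxidation (ene reaction then [2,3] shift) hydroxylates the (E)-methyl group of the electron-rich terminal alkene, the C2=C3 alkene being deactivated by the allylic acetate; no stereocentre is formed.

Step 2
Reactants: 2 (2E,6E)-8-hydroxy-3,7-dimethylocta-2,6-dien-1-yl acetate
Product: 3 (2E)-5-[(2S,3S)-3-(hydroxymethyl)-3-methyloxiran-2-yl]-3-methylpent-2-en-1-yl acetate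
Conditions: Ti(OiPr)4 (cat.), L-(+)-diethyl tartrate (cat.), t-BuOOH, 4 Å molecular sieves, CH2Cl2, −20 °C
Reagents that add atoms: tert-butyl hydroperoxide, CC(C)(C)OO
Why: Sharpless asymmetric epoxidation of the allylic alcohol; the L-(+)-tartrate catalyst should give the (2S,3S)-epoxy alcohol, as it does for (E)-2-methyl-2-alken-1-ols, which sets C11 and C12 as (S,S), and the alkene without a free allylic hydroxyl is not touched.

Step 3
Reactants: 3 (2E)-5-[(2S,3S)-3-(hydroxymethyl)-3-methyloxiran-2-yl]-3-methylpent-2-en-1-yl acetate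
Product: 4 west epoxy triflate
Conditions: Tf2O, 2,6-lutidine, CH2Cl2, −78 °C; used at once
Reagents that add atoms: trifluoromethanesulfonic anhydride, O=S(=O)(OS(=O)(=O)C(F)(F)F)C(F)(F)F
Why: O-sulfonylation of the primary alcohol at low temperature gives the most reactive leaving group for the later SN2 reaction at the hindered epoxy-carbinyl carbon C13; no stereocentre is affected.

Step 4
Reactants: 5 methyl (2R)-3-hydroxy-2-methylpropanoate
Product: 6 methyl (2R)-3-[(tert-butyldimethylsilyl)oxy]-2-methylpropanoate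
Conditions: TBSCl, imidazole, DMF, 23 °C
Reagents that add atoms: tert-butyldimethylsilyl chloride, CC(C)(C)[Si](C)(C)Cl
Why: Standard silylation of a primary alcohol; the stereocentre that becomes C15 is bought with the starting material and is not touched.

Step 5
Reactants: 6 methyl (2R)-3-[(tert-butyldimethylsilyl)oxy]-2-methylpropanoate
Product: 7 (2R)-3-[(tert-butyldimethylsilyl)oxy]-2-methylpropanal
Conditions: iBu2AlH (1.05 equiv), CH2Cl2, −78 °C
Reagents that add atoms: none
Why: Partial reduction of the ester stops at the aldehyde because the tetrahedral aluminate is stable at −78 °C; the α-stereocentre is kept by using the aldehyde cold and unpurified.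

Step 6
Reactants: 7 (2R)-3-[(tert-butyldimethylsilyl)oxy]-2-methylpropanal
Product: 8 methyl (2Z,4S)-5-[(tert-butyldimethylsilyl)oxy]-4-methylpent-2-enoate
Conditions: (CF3CH2O)2P(O)CH2CO2Me, KN(SiMe3)2, 18-crown-6, THF, −78 °C
Reagents that add atoms: methyl 2-[bis(2,2,2-trifluoroethoxy)phosphoryl]acetate, COC(=O)CP(=O)(OCC(F)(F)F)OCC(F)(F)F
Why: The Still–Gennari variant of the Horner–Wadsworth–Emmons reaction gives the (Z)-enoate that is needed for lactonisation; no new stereocentre is formed.

Step 7
Reactants: 8 methyl (2Z,4S)-5-[(tert-butyldimethylsilyl)oxy]-4-methylpent-2-enoate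
Product: 10 (5S)-5-methyl-5,6-dihydro-2H-pyran-2-one, via hydroxy ester 9 (not isolated)
Conditions: aq. HF, MeCN, 0 → 23 °C
Reagents that add atoms: none
Why: Acidic desilylation frees the hydroxyl, which closes onto the cis-disposed ester by transesterification to give the unsaturated δ-lactone.

Step 8
Reactants: 10 (5S)-5-methyl-5,6-dihydro-2H-pyran-2-one
Product: 11 (4R,5S)-5-methyl-4-[(phenylsulfanyl)methyl]oxan-2-one
Conditions: LiCu(CH2SPh)2 (from PhSMe, n-BuLi, DABCO; then CuI), THF, −78 → −30 °C; aq. NH4Cl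
Reagents that add atoms: LiCu(CH2SPh)2, [Li+].[Cu-](CSc1ccccc1)CSc1ccccc1
Why: Conjugate addition of a non-basic Gilman cuprate to the unsaturated δ-lactone; attack anti to the neighbouring methyl group should give the trans-4,5-disubstituted lactone, which sets C1 as (R) and brings in C14.

Step 9
Reactants: 11 (4R,5S)-5-methyl-4-[(phenylsulfanyl)methyl]oxan-2-one
Product: 12 (5R,6S)-7-hydroxy-2,6-dimethyl-5-[(phenylsulfanyl)methyl]hept-1-en-3-one
Conditions: CH2=C(CH3)Li (from 2-bromopropene, t-BuLi, Et2O), THF, −78 °C; AcOH, −78 °C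
Reagents that add atoms: isopropenyllithium, [Li]C(C)=C
Why: Addition of an alkenyllithium to a lactone stops after one addition because the lithium lactolate survives until the cold quench; this makes C3 a ketone and brings in C4, C5 and C18.

Step 10
Reactants: 12 (5R,6S)-7-hydroxy-2,6-dimethyl-5-[(phenylsulfanyl)methyl]hept-1-en-3-one
Product: 13 (5R,6S)-7-[(tert-butyldimethylsilyl)oxy]-2,6-dimethyl-5-[(phenylsulfanyl)methyl]hept-1-en-3-one
Conditions: TBSCl, imidazole, CH2Cl2, 0 → 23 °C
Reagents that add atoms: tert-butyldimethylsilyl chloride, CC(C)(C)[Si](C)(C)Cl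
Why: Silylation of the primary alcohol traps the open-chain hydroxy ketone and protects O16 for the rest of the route.

Step 11
Reactants: 13 (5R,6S)-7-[(tert-butyldimethylsilyl)oxy]-2,6-dimethyl-5-[(phenylsulfanyl)methyl]hept-1-en-3-one
Product: 15 (5R,6S)-7-[(tert-butyldimethylsilyl)oxy]-2,6-dimethyl-5-[(phenylsulfonyl)methyl]hept-1-en-3-one, via sulfoxide 14 (not isolated)
Conditions: mCPBA (2.2 equiv), CH2Cl2, 0 °C
Reagents that add atoms: 3-chloroperbenzoic acid, OOC(=O)c1cccc(Cl)c1
Why: Peracid oxidation of the sulfide to the sulfone; the electron-poor enone alkene is not epoxidised by a peracid under these conditions.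

Step 12
Reactants: 15 (5R,6S)-7-[(tert-butyldimethylsilyl)oxy]-2,6-dimethyl-5-[(phenylsulfonyl)methyl]hept-1-en-3-one
Product: 16 (3R,5R,6S)-7-[(tert-butyldimethylsilyl)oxy]-2,6-dimethyl-5-[(phenylsulfonyl)methyl]hept-1-en-3-ol
Conditions: (S)-2-methyl-CBS-oxazaborolidine (0.2 equiv), catecholborane, toluene, −78 °C
Reagents that add atoms: none
Why: Corey–Bakshi–Shibata reduction; with the alkenyl residue as the large group the (S)-catalyst should deliver hydride to give the (3R)-carbinol, and catecholborane at −78 °C avoids hydroboration of the alkene.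

Step 13
Reactants: 16 (3R,5R,6S)-7-[(tert-butyldimethylsilyl)oxy]-2,6-dimethyl-5-[(phenylsulfonyl)methyl]hept-1-en-3-ol
Product: 17 (1R,3R,4S)-5-[(tert-butyldimethylsilyl)oxy]-4-methyl-1-[(2S)-2-methyloxiran-2-yl]-3-[(phenylsulfonyl)methyl]pentan-1-ol
Conditions: Ti(OiPr)4 (cat.), D-(−)-diisopropyl tartrate (cat.), t-BuOOH, 4 Å molecular sieves, CH2Cl2, −20 °C
Reagents that add atoms: tert-butyl hydroperoxide, CC(C)(C)OO
Why: Hydroxyl-directed Sharpless epoxidation in the matched sense (D-(−)-tartrate for the (R)-carbinol) should give the erythro epoxy alcohol, which is (4S) and is also the diastereomer favoured by A(1,2) strain in a 2-substituted allylic alcohol.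

Step 14
Reactants: 17 (1R,3R,4S)-5-[(tert-butyldimethylsilyl)oxy]-4-methyl-1-[(2S)-2-methyloxiran-2-yl]-3-[(phenylsulfonyl)methyl]pentan-1-ol
Product: 18 east bis-silyl epoxy sulfone
Conditions: TBSCl, imidazole, DMAP (cat.), DMF, 23 → 40 °C
Reagents that add atoms: tert-butyldimethylsilyl chloride, CC(C)(C)[Si](C)(C)Cl
Why: Silylation of the secondary alcohol with the chloride and imidazole avoids a Lewis-acidic silyl triflate, which could make the neighbouring epoxide rearrange.

Step 15
Reactants: 18 east bis-silyl epoxy sulfone; 4 west epoxy triflate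
Product: 19 open-chain C14 sulfone (both C14 epimers)
Conditions: 18, n-BuLi (1.05 equiv), THF, −78 °C; then 4 (1.1 equiv), DMPU, −78 → −50 °C
Reagents that add atoms: none
Why: SN2 alkylation of the α-sulfonyl carbanion (the only acidic C–H in 18) by the primary triflate forms C13–C14; at these temperatures the carbanion should touch neither epoxide nor the acetate, and the C14 stereocentre is removed in step 16.

Step 16
Reactants: 19 open-chain C14 sulfone (both C14 epimers)
Product: 21 open-chain C6 allylic alcohol, via C6 acetate 20 (not isolated)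
Conditions: Na(Hg) (5 %), Na2HPO4, MeOH–THF, −20 → 0 °C; then K2CO3 (cat.), MeOH, 23 °C
Reagents that add atoms: none
Why: Buffered sodium amalgam cleaves the alkyl phenyl sulfone by electron transfer without harming epoxides or silyl ethers, and methanolysis of the acetate then frees the C6 alcohol.

Step 17
Reactants: 21 open-chain C6 allylic alcohol
Product: 23 open-chain bis-epoxy C6 allylic phenyl sulfone, via allylic mesylate 22 (not isolated)
Conditions: MsCl, Et3N, CH2Cl2, −40 °C; then PhSO2Na, Bu4NI (cat.), DMF, 0 → 23 °C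
Reagents that add atoms: sodium benzenesulfinate, [Na+].[O-]S(=O)c1ccccc1 (to 23); methanesulfonyl chloride, CS(=O)(=O)Cl (to 22 only)
Why: The primary allylic alcohol is activated as its mesylate and benzenesulfinate is S-alkylated by SN2 substitution, with no π-allyl intermediate, so the (E) geometry is kept and the acidic sulfone enters only after all carbanion chemistry is done.

Step 18
Reactants: 23 open-chain bis-epoxy C6 allylic phenyl sulfone
Product: 24 macrocyclic C4 tertiary alcohol with C6 sulfone (both C6 epimers)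
Conditions: LiN(SiMe3)2 (2 equiv), THF (2 mM), −78 → 40 °C; aq. NH4Cl
Reagents that add atoms: none
Why: The amide base removes a C6 proton, the only C–H acid within its reach (allylic and α to the sulfone), and the lithiated allyl sulfone attacks C5, the unsubstituted carbon of the 2,2-disubstituted oxirane, in an SN2 reaction that forms C5–C6 and releases the C4 lithium alkoxide, lithium acting as the Lewis acid for the oxirane. The closest known reaction type is the intramolecular alkylation of sulfone- or sulfide-stabilised allylic carbanions by epoxides that is used to close 14-membered cembrane rings. The ring closes in the 14-endo-tet epoxide-opening mode (both oxirane carbons become ring members and the oxygen ends as the exocyclic C4 hydroxyl), which costs no strain in a ring of this size. C4 keeps its (S) configuration because no bond to it is broken, and the new stereocentre C6 is not controlled and is erased in step 19. The step needs attack at C5 and not at C4 or at the C11–C12 oxirane, α- and not γ-attack of the allyl anion, and ring closure and not oligomerisation: quaternary C4 is closed to SN2, the trisubstituted oxirane is hindered and could be reached from C6 only through a six- or seven-membered ring that would have to hold the (E)-C7=C8 alkene, lithiated allyl sulfones alkylate at the sulfonyl-bearing carbon, and 2 mM concentration suppresses intermolecular reaction. Release of oxirane strain makes the closure irreversible.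

Step 19
Reactants: 24 macrocyclic C4 tertiary alcohol with C6 sulfone (both C6 epimers)
Product: 25 (1R,3R,4S,7E,11S,12S,15S)-3,16-bis[(tert-butyldimethylsilyl)oxy]-11,12-epoxycembr-7-en-4-ol
Conditions: Na(Hg) (5 %), Na2HPO4, MeOH–THF, −20 °C
Reagents that add atoms: none
Why: Reductive desulfonylation by electron transfer; the allyl anion should be protonated at its less substituted end C6, which keeps the (E)-trisubstituted C7=C8 alkene and erases the C6 stereocentre, while the buffer protects epoxide and silyl ethers.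

Step 20
Reactants: 25 (1R,3R,4S,7E,11S,12S,15S)-3,16-bis[(tert-butyldimethylsilyl)oxy]-11,12-epoxycembr-7-en-4-ol
Product: 27 (1R,3R,4S,7E,11S,12S,15S)-11,12-epoxycembr-7-ene-3,4,16-triol, via mono-silyl ether 26 (not isolated)
Conditions: Bu4NF, THF, 0 → 23 °C
Reagents that add atoms: none
Why: Fluoride-induced desilylation removes both silyl ethers, the primary one first; epoxide, alkene and tertiary alcohol are inert to fluoride.

Step 21
Reactants: 27 (1R,3R,4S,7E,11S,12S,15S)-11,12-epoxycembr-7-ene-3,4,16-triol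
Product: 30 (1R,3R,4S,7E,11S,12S,15S)-11,12-epoxy-4-hydroxycembr-7-en-16,3-olide, via hydroxy aldehyde 28 (not isolated), via lactol 29 (not isolated)
Conditions: TEMPO (cat.), PhI(OAc)2, CH2Cl2, 23 °C
Reagents that add atoms: none
Why: Nitroxyl-catalysed oxidative lactonisation: the oxoammonium ion oxidises only the primary alcohol, the C3 hydroxyl traps the aldehyde as the six-membered lactol, and the lactol is oxidised to the δ-lactone; this reagent pair is known to spare secondary and tertiary vicinal diols in polyols, and C15 keeps its configuration, which is also the thermodynamically preferred all-equatorial one.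

Step 22
Reactants: 30 (1R,3R,4S,7E,11S,12S,15S)-11,12-epoxy-4-hydroxycembr-7-en-16,3-olide
Product: 31 (1R,3R,4S,7S,11S,12S,15S)-11,12-epoxy-7-hydroperoxy-4-hydroxycembr-8(19)-en-16,3-olide (target)
Conditions: O2, tetraphenylporphyrin (cat.), visible light, CH2Cl2, 0 °C
Reagents that add atoms: oxygen (reacting as singlet oxygen), O=O
Why: Schenck ene reaction; the cis effect directs hydrogen abstraction to the more crowded side of the trisubstituted alkene (C6 and the C19 methyl), abstraction from C19 with C7–O bond formation gives the exocyclic alkene and the secondary hydroperoxide, and the (7S) configuration should arise from attack on the outer face of the alkene in the macrocycle, the 7-epimer and the C8 hydroperoxide regioisomer being removed by chromatography.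

Compound list
1 | geranyl acetate, (2E)-3,7-dimethylocta-2,6-dien-1-yl acetate | CC(C)=CCC/C(C)=C/COC(C)=O | starting material
2 | (2E,6E)-8-hydroxy-3,7-dimethylocta-2,6-dien-1-yl acetate | CC(=O)OC/C=C(\C)CC/C=C(\C)CO | intermediate
3 | (2E)-5-[(2S,3S)-3-(hydroxymethyl)-3-methyloxiran-2-yl]-3-methylpent-2-en-1-yl acetate | CC(=O)OC/C=C(\C)CC[C@@H]1O[C@@]1(C)CO | intermediate
4 | west epoxy triflate, (2E)-3-methyl-5-[(2S,3S)-3-methyl-3-({[(trifluoromethyl)sulfonyl]oxy}methyl)oxiran-2-yl]pent-2-en-1-yl acetate | CC(=O)OC/C=C(\C)CC[C@@H]1O[C@@]1(C)COS(=O)(=O)C(F)(F)F | intermediate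
5 | methyl (2R)-3-hydroxy-2-methylpropanoate | COC(=O)[C@H](C)CO | starting material
6 | methyl (2R)-3-[(tert-butyldimethylsilyl)oxy]-2-methylpropanoate | COC(=O)[C@H](C)CO[Si](C)(C)C(C)(C)C | intermediate
7 | (2R)-3-[(tert-butyldimethylsilyl)oxy]-2-methylpropanal | O=C[C@H](C)CO[Si](C)(C)C(C)(C)C | intermediate
8 | methyl (2Z,4S)-5-[(tert-butyldimethylsilyl)oxy]-4-methylpent-2-enoate | COC(=O)/C=C\[C@H](C)CO[Si](C)(C)C(C)(C)C | intermediate
9 | methyl (2Z,4S)-5-hydroxy-4-methylpent-2-enoate (formed in the flask in step 7) | COC(=O)/C=C\[C@H](C)CO | intermediate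
10 | (5S)-5-methyl-5,6-dihydro-2H-pyran-2-one | O=C1C=C[C@H](C)CO1 | intermediate
11 | (4R,5S)-5-methyl-4-[(phenylsulfanyl)methyl]oxan-2-one | O=C1C[C@@H](CSc2ccccc2)[C@H](C)CO1 | intermediate
12 | (5R,6S)-7-hydroxy-2,6-dimethyl-5-[(phenylsulfanyl)methyl]hept-1-en-3-one | C=C(C)C(=O)C[C@@H](CSc1ccccc1)[C@H](C)CO | intermediate
13 | (5R,6S)-7-[(tert-butyldimethylsilyl)oxy]-2,6-dimethyl-5-[(phenylsulfanyl)methyl]hept-1-en-3-one | C=C(C)C(=O)C[C@@H](CSc1ccccc1)[C@H](C)CO[Si](C)(C)C(C)(C)C | intermediate
14 | (5R,6S)-7-[(tert-butyldimethylsilyl)oxy]-2,6-dimethyl-5-[(phenylsulfinyl)methyl]hept-1-en-3-one, both sulfur epimers (formed in the flask in step 11) | C=C(C)C(=O)C[C@@H](CS(=O)c1ccccc1)[C@H](C)CO[Si](C)(C)C(C)(C)C | intermediate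
15 | (5R,6S)-7-[(tert-butyldimethylsilyl)oxy]-2,6-dimethyl-5-[(phenylsulfonyl)methyl]hept-1-en-3-one | C=C(C)C(=O)C[C@@H](CS(=O)(=O)c1ccccc1)[C@H](C)CO[Si](C)(C)C(C)(C)C | intermediate
16 | (3R,5R,6S)-7-[(tert-butyldimethylsilyl)oxy]-2,6-dimethyl-5-[(phenylsulfonyl)methyl]hept-1-en-3-ol | C=C(C)[C@H](O)C[C@@H](CS(=O)(=O)c1ccccc1)[C@H](C)CO[Si](C)(C)C(C)(C)C | intermediate
17 | (1R,3R,4S)-5-[(tert-butyldimethylsilyl)oxy]-4-methyl-1-[(2S)-2-methyloxiran-2-yl]-3-[(phenylsulfonyl)methyl]pentan-1-ol | O=S(=O)(c1ccccc1)C[C@H](C[C@@H](O)[C@@](C)(O1)C1)[C@H](C)CO[Si](C)(C)C(C)(C)C | intermediate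
18 | east bis-silyl epoxy sulfone, (2S)-2-{(1R,3R,4S)-1,5-bis[(tert-butyldimethylsilyl)oxy]-4-methyl-3-[(phenylsulfonyl)methyl]pentyl}-2-methyloxirane | O=S(=O)(c1ccccc1)C[C@H](C[C@@H](O[Si](C)(C)C(C)(C)C)[C@@](C)(O1)C1)[C@H](C)CO[Si](C)(C)C(C)(C)C | intermediate
19 | open-chain C14 sulfone, (1R,3R,4S,7E,11S,12S,15S)-6-acetoxy-3,16-bis[(tert-butyldimethylsilyl)oxy]-4,5:11,12-diepoxy-14-(phenylsulfonyl)-5,6-secocembr-7-ene, both C14 epimers | CC(=O)OC/C=C(\C)CC[C@@H]1O[C@@]1(C)CC(S(=O)(=O)c1ccccc1)[C@H](C[C@@H](O[Si](C)(C)C(C)(C)C)[C@@](C)(O1)C1)[C@H](C)CO[Si](C)(C)C(C)(C)C | intermediate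
20 | C6 acetate, (1R,3R,4S,7E,11S,12S,15S)-6-acetoxy-3,16-bis[(tert-butyldimethylsilyl)oxy]-4,5:11,12-diepoxy-5,6-secocembr-7-ene (formed in the flask in step 16) | CC(=O)OC/C=C(\C)CC[C@@H]1O[C@@]1(C)CC[C@H](C[C@@H](O[Si](C)(C)C(C)(C)C)[C@@](C)(O1)C1)[C@H](C)CO[Si](C)(C)C(C)(C)C | intermediate
21 | open-chain C6 allylic alcohol, (1R,3R,4S,7E,11S,12S,15S)-3,16-bis[(tert-butyldimethylsilyl)oxy]-4,5:11,12-diepoxy-5,6-secocembr-7-en-6-ol | OC/C=C(\C)CC[C@@H]1O[C@@]1(C)CC[C@H](C[C@@H](O[Si](C)(C)C(C)(C)C)[C@@](C)(O1)C1)[C@H](C)CO[Si](C)(C)C(C)(C)C | intermediate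
22 | allylic mesylate, the C6 methanesulfonate of 21 (formed in the flask in step 17) | CS(=O)(=O)OC/C=C(\C)CC[C@@H]1O[C@@]1(C)CC[C@H](C[C@@H](O[Si](C)(C)C(C)(C)C)[C@@](C)(O1)C1)[C@H](C)CO[Si](C)(C)C(C)(C)C | intermediate
23 | open-chain bis-epoxy C6 allylic phenyl sulfone, (1R,3R,4S,7E,11S,12S,15S)-3,16-bis[(tert-butyldimethylsilyl)oxy]-4,5:11,12-diepoxy-6-(phenylsulfonyl)-5,6-secocembr-7-ene | O=S(=O)(c1ccccc1)C/C=C(\C)CC[C@@H]1O[C@@]1(C)CC[C@H](C[C@@H](O[Si](C)(C)C(C)(C)C)[C@@](C)(O1)C1)[C@H](C)CO[Si](C)(C)C(C)(C)C | intermediate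
24 | macrocyclic C4 tertiary alcohol with C6 sulfone, (1R,3R,4S,7E,11S,12S,15S)-3,16-bis[(tert-butyldimethylsilyl)oxy]-11,12-epoxy-6-(phenylsulfonyl)cembr-7-en-4-ol, both C6 epimers | O=S(=O)(c1ccccc1)C1/C=C(\C)CC[C@@H]2O[C@@]2(C)CC[C@H](C[C@@H](O[Si](C)(C)C(C)(C)C)[C@@](C)(O)C1)[C@H](C)CO[Si](C)(C)C(C)(C)C | intermediate
25 | (1R,3R,4S,7E,11S,12S,15S)-3,16-bis[(tert-butyldimethylsilyl)oxy]-11,12-epoxycembr-7-en-4-ol | C1/C=C(\C)CC[C@@H]2O[C@@]2(C)CC[C@H](C[C@@H](O[Si](C)(C)C(C)(C)C)[C@@](C)(O)C1)[C@H](C)CO[Si](C)(C)C(C)(C)C | intermediate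
26 | mono-silyl ether, (1R,3R,4S,7E,11S,12S,15S)-3-[(tert-butyldimethylsilyl)oxy]-11,12-epoxycembr-7-ene-4,16-diol (formed in the flask in step 20) | C1/C=C(\C)CC[C@@H]2O[C@@]2(C)CC[C@H](C[C@@H](O[Si](C)(C)C(C)(C)C)[C@@](C)(O)C1)[C@H](C)CO | intermediate
27 | (1R,3R,4S,7E,11S,12S,15S)-11,12-epoxycembr-7-ene-3,4,16-triol | C1/C=C(\C)CC[C@@H]2O[C@@]2(C)CC[C@H](C[C@@H](O)[C@@](C)(O)C1)[C@H](C)CO | intermediate
28 | hydroxy aldehyde, (1R,3R,4S,7E,11S,12S,15S)-11,12-epoxy-3,4-dihydroxycembr-7-en-16-al (formed in the flask in step 21) | C1/C=C(\C)CC[C@@H]2O[C@@]2(C)CC[C@H](C[C@@H](O)[C@@](C)(O)C1)[C@H](C)C=O | intermediate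
29 | lactol, (1R,3R,4S,7E,11S,12S,15S)-3,16:11,12-diepoxycembr-7-ene-4,16-diol, both C16 epimers (formed in the flask in step 21) | C1/C=C(\C)CC[C@@H]2O[C@@]2(C)CC[C@H](C[C@@H](O3)[C@@](C)(O)C1)[C@H](C)C3O | intermediate
30 | (1R,3R,4S,7E,11S,12S,15S)-11,12-epoxy-4-hydroxycembr-7-en-16,3-olide | C1/C=C(\C)CC[C@@H]2O[C@@]2(C)CC[C@H](C[C@@H](O3)[C@@](C)(O)C1)[C@H](C)C3=O | intermediate
31 | (1R,3R,4S,7S,11S,12S,15S)-11,12-epoxy-7-hydroperoxy-4-hydroxycembr-8(19)-en-16,3-olide, CNP0319766.2 | C=C1CC[C@@H]2O[C@@]2(C)CC[C@@H]2C[C@@H](OC(=O)[C@H]2C)[C@@](C)(O)CC[C@@H]1OO | target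

Total step count: 22. Longest linear sequence: 19 steps (steps 4–22, from 5); the west fragment (steps 1–3) joins in step 15.

Steps most likely to fail

Step 18 (ring closure). The slow 14-membered closure may be outrun by intermolecular epoxide opening (oligomerisation) or by decay of the anion, because a sulfonyl-stabilised carbanion is a weak nucleophile towards an oxirane next to a quaternary centre. The fallback changes the nucleophile to the more reactive sulfur-stabilised allyl anion of a sulfide. It sets out from 21: PhSSPh and Bu3P convert the alcohol into the open-chain allylic phenyl sulfide F1; n-BuLi and DABCO in THF at −78 °C under high dilution close the ring through the same C5–C6 bond to the macrocyclic sulfide F2; (NH4)6Mo7O24 and H2O2 in EtOH at 0 °C then oxidise sulfur only, and the route is rejoined at 24.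

Step 22 (ene reaction). Facial selectivity at C7 rests on the conformation of the macrocycle alone and may be poor, and hydrogen abstraction from C6 competes and leads to the tertiary C8 hydroperoxide. The fallback replaces substrate control at C7 by reagent control. It sets out from 30: photo-oxygenation as in step 22 followed by PPh3 in the same flask gives the C7 allylic alcohols F3 (both epimers, the tertiary regioisomer being separated); Dess–Martin periodinane converts both epimers into the single α-methylene ketone F4; (S)-2-methyl-CBS-oxazaborolidine and catecholborane give the (7R)-alcohol F5; MsCl and Et3N at −78 °C give the mesylate F6; anhydrous H2O2 in Et2O at low temperature displaces the mesylate with inversion and returns to 31.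

Step 19 (allylic desulfonylation). The allyl anion may be protonated at C8, which moves the double bond to C6=C7, or the alkene geometry may scramble. The fallback replaces electron transfer by palladium-catalysed hydride substitution: from 24, PdCl2(dppp) (cat.) and LiBHEt3 in THF at −20 °C deliver hydride to the less substituted end of the π-allyl complex and return to 25, the low temperature being chosen to spare the epoxide; no new compound is made (F0).

Further compounds
F1 | step 18 | open-chain allylic phenyl sulfide, (1R,3R,4S,7E,11S,12S,15S)-3,16-bis[(tert-butyldimethylsilyl)oxy]-4,5:11,12-diepoxy-6-(phenylsulfanyl)-5,6-secocembr-7-ene | c1ccccc1SC/C=C(\C)CC[C@@H]1O[C@@]1(C)CC[C@H](C[C@@H](O[Si](C)(C)C(C)(C)C)[C@@](C)(O1)C1)[C@H](C)CO[Si](C)(C)C(C)(C)C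
F2 | step 18 | macrocyclic sulfide, (1R,3R,4S,7E,11S,12S,15S)-3,16-bis[(tert-butyldimethylsilyl)oxy]-11,12-epoxy-6-(phenylsulfanyl)cembr-7-en-4-ol, both C6 epimers | c1ccccc1SC1/C=C(\C)CC[C@@H]2O[C@@]2(C)CC[C@H](C[C@@H](O[Si](C)(C)C(C)(C)C)[C@@](C)(O)C1)[C@H](C)CO[Si](C)(C)C(C)(C)C
F0 | step 19 | none | none
F3 | step 22 | C7 allylic alcohols, (1R,3R,4S,11S,12S,15S)-11,12-epoxy-4,7-dihydroxycembr-8(19)-en-16,3-olide, both C7 epimers | C=C1CC[C@@H]2O[C@@]2(C)CC[C@@H]2C[C@@H](OC(=O)[C@H]2C)[C@@](C)(O)CCC1O
F4 | step 22 | α-methylene ketone, (1R,3R,4S,11S,12S,15S)-11,12-epoxy-4-hydroxy-7-oxocembr-8(19)-en-16,3-olide | C=C1CC[C@@H]2O[C@@]2(C)CC[C@@H]2C[C@@H](OC(=O)[C@H]2C)[C@@](C)(O)CCC1=O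
F5 | step 22 | (7R)-alcohol, (1R,3R,4S,7R,11S,12S,15S)-11,12-epoxy-4,7-dihydroxycembr-8(19)-en-16,3-olide | C=C1CC[C@@H]2O[C@@]2(C)CC[C@@H]2C[C@@H](OC(=O)[C@H]2C)[C@@](C)(O)CC[C@H]1O
F6 | step 22 | (7R)-mesylate, the C7 methanesulfonate of F5 | C=C1CC[C@@H]2O[C@@]2(C)CC[C@@H]2C[C@@H](OC(=O)[C@H]2C)[C@@](C)(O)CC[C@H]1OS(C)(=O)=O
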